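The route rests on cutting the C2=C3 double bond and tying the C6 oxygen to C1 as an ester. Ring-closing metathesis of a C6 acrylate onto the 1,1-disubstituted C3 alkene forms C2=C3 inside a seven-membered lactone (C1–C6 plus O), which can hold only a cis double bond: C1 ends cis to C4, C20 trans, and C1 (carbonyl) is distinguished from C20. The precursor is the C6 acrylate of a (6S,7R)-6,7-diol with free C7 hydroxyl and silylated C12 and C20 hydroxyls, built from geranyl acetate. After reduction, the C6 oxygen becomes the leaving group displaced by the C7 hydroxyl, giving the (6R,7R) epoxide.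

Key step: step 14

Assumption: geranyl acetate, 2-methylidenepropane-1,3-diol and (+)-B-methoxydiisopinocampheylborane (the enantiomer made from (−)-α-pinene) are taken as purchased; target numbering (C1–C16, C20 on C3) is used for all intermediates.

Step 1
Reactants: 1 geranyl acetate
Product: 2 (2E,6E)-8-hydroxygeranyl acetate (target C12 as CH2OH)
Conditions: SeO2 (cat.), t-BuOOH, salicylic acid (cat.), CH2Cl2, rt
Reagents that add atoms: tert-butyl hydroperoxide CC(C)(C)OO (oxygen relayed by catalytic SeO2)
Why: Riley-type allylic oxidation (ene reaction, then [2,3]-sigmatropic shift) should attack the (E)-methyl of the electron-rich distal alkene, the other alkene being deactivated by the allylic acetate, and any aldehyde formed is already the product of step 2; no stereocenter is formed.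

Step 2
Reactants: 2 (2E,6E)-8-hydroxygeranyl acetate
Product: 3 (2E,6E)-8-oxogeranyl acetate (C12 aldehyde)
Conditions: MnO2 (activated, excess), CH2Cl2, rt
Reagents that add atoms: none
Why: Allylic alcohol oxidation on MnO2 stops at the enal and should leave the (E) geometry and the acetate untouched.

Step 3
Reactants: 3 (2E,6E)-8-oxogeranyl acetate
Product: 4 (12R)-homoallylic alcohol, C13–C14 as an allyl group
Conditions: (+)-B-methoxydiisopinocampheylborane, allylMgBr, Et2O, −78 °C to rt; then 3, −78 °C; then HOCH2CH2NH2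
Reagents that add atoms: allylmagnesium bromide C=CC[Mg]Br
Why: Brown allylation: the allylborane carrying isopinocampheyl groups from (−)-α-pinene is expected to add through a closed chair transition state to the Re face of the enal, setting C12 as R under reagent control, and the non-oxidative ethanolamine work-up spares the acetate.

Step 4
Reactants: 4 (12R)-homoallylic alcohol
Product: 5 C12 tert-butyldimethylsilyl ether of 4
Conditions: TBSCl, imidazole, DMF, rt
Reagents that add atoms: tert-butyldimethylsilyl chloride CC(C)(C)[Si](C)(C)Cl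
Why: Silylation of a secondary alcohol with a silyl chloride and imidazole; the C12 configuration is not touched.

Step 5
Reactants: 5 C12 silyl ether with terminal alkene
Product: 6 (8R)-8-silyloxy-(2E,6E)-farnesyl acetate (C14=C15 isopropylidene in place)
Conditions: 2-methylbut-2-ene (excess), second-generation Grubbs catalyst RuCl2(H2IMes)(PCy3)(=CHPh) (3 mol%), CH2Cl2, 35 °C
Reagents that add atoms: 2-methylbut-2-ene CC=C(C)C
Why: Olefin cross-metathesis of the only monosubstituted alkene with excess 2-methylbut-2-ene should install the isopropylidene terminus, the trisubstituted chain alkenes reacting far more slowly.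

Step 6
Reactants: 6 (8R)-8-silyloxyfarnesyl acetate
Product: 7 (8R)-8-silyloxy-(2E,6E)-farnesol (free C5 hydroxyl)
Conditions: K2CO3 (cat.), MeOH, rt
Reagents that add atoms: none
Why: Base-catalysed transesterification (methanolysis) frees the primary allylic alcohol while the silyl ether stays.

Step 7
Reactants: 7 (8R)-8-silyloxyfarnesol
Product: 8 (6S,7S)-epoxy alcohol (C5 hydroxyl free)
Conditions: Ti(OiPr)4 (10 mol%), L-(+)-diethyl tartrate (12 mol%), t-BuOOH, 4 Å molecular sieves, CH2Cl2, −20 °C
Reagents that add atoms: tert-butyl hydroperoxide CC(C)(C)OO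
Why: Sharpless asymmetric epoxidation: the titanium tartrate complex binds the only free allylic alcohol and, with the L-(+)-tartrate, should deliver oxygen to the face that gives the (2S,3S)-epoxy alcohol (C6 S, C7 S), the other alkenes having no directing hydroxyl.

Step 8
Reactants: 8 (6S,7S)-epoxy alcohol
Product: 9 (6S,7R)-5,6,7-triol
Conditions: HClO4 (cat., dilute aq.), THF/H2O, 0 °C
Reagents that add atoms: water O
Why: Acid-catalysed epoxide hydrolysis: water should attack the protonated epoxide at the tertiary carbon C7 from the rear (borderline SN2), inverting C7 to R while C6 keeps its oxygen and stays S.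

Step 9
Reactants: 9 (6S,7R)-5,6,7-triol
Product: 11 terminal C5–C6 epoxide with free C7 hydroxyl (6S,7R), via primary tosylate 10 (not isolated)
Conditions: TsCl (1.05 equiv), Et3N, Bu2SnO (2 mol%), CH2Cl2, 0 °C; then DBU, rt
Reagents that add atoms: p-toluenesulfonyl chloride Cc1ccc(cc1)S(Cl)(=O)=O (its sulfonyl group is held only by the unisolated tosylate 10, not by 11)
Why: Tin-catalysed selective sulfonylation of the primary hydroxyl of a 1,2-diol and 3-exo-tet Williamson closure by the C6 oxygen; only the C5–O bond is broken, so C6 and C7 keep their configuration, and the amidine base avoids the free alkoxide that could trigger Payne rearrangement.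

Step 10
Reactants: 12 2-methylidenepropane-1,3-diol
Product: 13 mono-tert-butyldimethylsilyl ether of 12
Conditions: NaH (1.0 equiv), THF, 0 °C; TBSCl (1.0 equiv)
Reagents that add atoms: tert-butyldimethylsilyl chloride CC(C)(C)[Si](C)(C)Cl
Why: Monosilylation of a symmetric diol through its sparingly soluble monosodium alkoxide.

Step 11
Reactants: 13 mono-silyl ether
Product: 14 2-(silyloxymethyl)allyl chloride
Conditions: N-chlorosuccinimide, PPh3, THF, 0 °C to rt
Reagents that add atoms: N-chlorosuccinimide O=C1CCC(=O)N1Cl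
Why: Appel-type chlorination of a primary allylic alcohol; the allyl unit is symmetric about its double bond, so allylic transposition gives the same compound.

Step 12
Reactants: 11 terminal epoxide; 14 2-(silyloxymethyl)allyl chloride
Product: 16 (6S,7R)-6,7-diol with the C3 methylidene and C20 silyl ether in place, via allylic Grignard reagent 15 (not isolated)
Conditions: 14, Mg (activated), THF, 0 °C, slow addition; then 11, CuBr·SMe2 (10 mol%), THF, −40 to −10 °C; aq. NH4Cl
Reagents that add atoms: magnesium [Mg] (held only by the unisolated reagent 15, not by 16)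
Why: Copper-catalysed opening of a terminal epoxide by an allylic Grignard reagent at the unhindered CH2 (C5) forms the C4–C5 bond and leaves C6 (S) and C7 (R) untouched; one equivalent of reagent is spent on the tertiary hydroxyl.

Step 13
Reactants: 16 (6S,7R)-6,7-diol; 17 acryloyl chloride
Product: 18 C6 acrylate with free C7 hydroxyl (metathesis precursor)
Conditions: iPr2NEt, CH2Cl2, −78 to −20 °C
Reagents that add atoms: none
Why: Acylation with an acid chloride should select the secondary C6 hydroxyl over the tertiary C7 hydroxyl, C12 and C20 being blocked as silyl ethers.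

Step 14
Reactants: 18 C6 acrylate
Product: 19 seven-membered α,β-unsaturated lactone (C1 carbonyl, ring oxygen on C6)
Conditions: second-generation Grubbs catalyst RuCl2(H2IMes)(PCy3)(=CHPh) (10 mol%, two portions), 1,4-benzoquinone (20 mol%), toluene (2 mM), 80 °C, argon sparge
Reagents that add atoms: none
Why: The ruthenium alkylidene exchanges with one alkene terminus and then passes through intramolecular [2+2] cycloaddition and cycloreversion with the other, joining C2 to C3 and expelling ethene, which is swept out. The closest known reaction type is ring-closing metathesis of acrylate esters with 1,1-disubstituted alkenes to trisubstituted α,β-unsaturated lactones under second-generation ruthenium catalysts. The one ring closed is the seven-membered lactone (C1, C2, C3, C4, C5, C6 and the ester oxygen), formed by joining the two alkene carbons tethered through the C6 ester. No stereocenter is created; the C2=C3 geometry is dictated by the ring, which cannot hold a trans double bond, so C1 must lie cis to C4. The step needs chemoselectivity over the trisubstituted C10=C11 and C14=C15 alkenes and over intermolecular metathesis: the alternatives would be eight- and twelve-membered closures, trisubstituted alkenes engage the catalyst more slowly, and high dilution suppresses dimerisation. The free C7 hydroxyl and both silyl ethers should be inert, and benzoquinone is added against ruthenium hydrides that could shift double bonds.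

Step 15
Reactants: 19 unsaturated lactone
Product: 20 1,6,7-triol (C1 and C4 cis on C2=C3)
Conditions: iBu2AlH (5 equiv), CH2Cl2, −78 to 0 °C; aq. potassium sodium tartrate
Reagents that add atoms: none
Why: Hydride reduction of an α,β-unsaturated lactone with iBu2AlH proceeds by 1,2-addition through the lactol to the allylic diol, freeing C1 as CH2OH and C6 as a secondary alcohol without moving the C2=C3 double bond.

Step 16
Reactants: 20 1,6,7-triol
Product: 21 C1 acetate with free C6 and C7 hydroxyls
Conditions: Ac2O (1.1 equiv), 2,4,6-collidine, CH2Cl2, −20 to 0 °C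
Reagents that add atoms: acetic anhydride CC(=O)OC(C)=O
Why: Acylation under mild base should distinguish the unhindered primary allylic C1 hydroxyl from the hindered secondary C6 and tertiary C7 hydroxyls.

Step 17
Reactants: 21 C1 acetate 6,7-diol
Product: 23 (6R,7R)-epoxide with C12 and C20 silyl ethers, via C6 mesylate 22 (not isolated)
Conditions: MsCl, Et3N, CH2Cl2, −10 °C; then DBU, rt
Reagents that add atoms: methanesulfonyl chloride CS(Cl)(=O)=O (its sulfonyl group is held only by the unisolated mesylate 22, not by 23)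
Why: Sulfonylation of the secondary C6 hydroxyl and intramolecular SN2 displacement by the C7 oxygen (3-exo-tet) invert C6 and keep C7, giving the (6R,7R) trans epoxide; the non-nucleophilic amidine base leaves the C1 acetate in place.

Step 18
Reactants: 23 bis-silyl epoxy acetate
Product: 24 CNP0323680.1
Conditions: Bu4NF/AcOH (1:1), THF, rt
Reagents that add atoms: none
Why: Fluoride-induced cleavage of both silyl ethers; acetic acid buffers the alkoxides so that the acetate is neither hydrolysed nor moved and the epoxide is not opened, and C1 and C20 lie trans on the alkene, so no intramolecular acyl shift is possible.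

Compound list
1 | geranyl acetate, (2E)-3,7-dimethylocta-2,6-dien-1-yl acetate | CC(C)=CCC/C(C)=C/COC(C)=O | starting material
2 | (2E,6E)-8-hydroxy-3,7-dimethylocta-2,6-dien-1-yl acetate | CC(=O)OC/C=C(\C)CC/C=C(\C)CO | intermediate
3 | (2E,6E)-3,7-dimethyl-8-oxoocta-2,6-dien-1-yl acetate | CC(=O)OC/C=C(\C)CC/C=C(\C)C=O | intermediate
4 | (2E,6E,8R)-8-hydroxy-3,7-dimethylundeca-2,6,10-trien-1-yl acetate | CC(=O)OC/C=C(\C)CC/C=C(\C)[C@H](O)CC=C | intermediate
5 | (2E,6E,8R)-8-[(tert-butyldimethylsilyl)oxy]-3,7-dimethylundeca-2,6,10-trien-1-yl acetate | CC(=O)OC/C=C(\C)CC/C=C(\C)[C@H](O[Si](C)(C)C(C)(C)C)CC=C | intermediate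
6 | (2E,6E,8R)-8-[(tert-butyldimethylsilyl)oxy]-3,7,11-trimethyldodeca-2,6,10-trien-1-yl acetate | CC(=O)OC/C=C(\C)CC/C=C(\C)[C@H](O[Si](C)(C)C(C)(C)C)CC=C(C)C | intermediate
7 | (2E,6E,8R)-8-[(tert-butyldimethylsilyl)oxy]-3,7,11-trimethyldodeca-2,6,10-trien-1-ol | OC/C=C(\C)CC/C=C(\C)[C@H](O[Si](C)(C)C(C)(C)C)CC=C(C)C | intermediate
8 | [(2S,3S)-3-{(3E,5R)-5-[(tert-butyldimethylsilyl)oxy]-4,8-dimethylnona-3,7-dien-1-yl}-3-methyloxiran-2-yl]methanol | OC[C@@H]1O[C@@]1(C)CC/C=C(\C)[C@H](O[Si](C)(C)C(C)(C)C)CC=C(C)C | intermediate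
9 | (2S,3R,6E,8R)-8-[(tert-butyldimethylsilyl)oxy]-3,7,11-trimethyldodeca-6,10-diene-1,2,3-triol | OC[C@H](O)[C@](C)(O)CC/C=C(\C)[C@H](O[Si](C)(C)C(C)(C)C)CC=C(C)C | intermediate
10 | (2S,3R,6E,8R)-8-[(tert-butyldimethylsilyl)oxy]-2,3-dihydroxy-3,7,11-trimethyldodeca-6,10-dien-1-yl 4-methylbenzenesulfonate | Cc1ccc(cc1)S(=O)(=O)OC[C@H](O)[C@](C)(O)CC/C=C(\C)[C@H](O[Si](C)(C)C(C)(C)C)CC=C(C)C | intermediate
11 | (2R,5E,7R)-7-[(tert-butyldimethylsilyl)oxy]-6,10-dimethyl-2-[(2S)-oxiran-2-yl]undeca-5,9-dien-2-ol | C1O[C@@H]1[C@](C)(O)CC/C=C(\C)[C@H](O[Si](C)(C)C(C)(C)C)CC=C(C)C | intermediate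
12 | 2-methylidenepropane-1,3-diol | C=C(CO)CO | starting material
13 | 2-({[tert-butyl(dimethyl)silyl]oxy}methyl)prop-2-en-1-ol | C=C(CO)CO[Si](C)(C)C(C)(C)C | intermediate
14 | tert-butyl{[2-(chloromethyl)prop-2-en-1-yl]oxy}dimethylsilane | C=C(CCl)CO[Si](C)(C)C(C)(C)C | intermediate
15 | [2-({[tert-butyl(dimethyl)silyl]oxy}methyl)prop-2-en-1-yl]magnesium chloride | C=C(C[Mg]Cl)CO[Si](C)(C)C(C)(C)C | intermediate
16 | (5S,6R,9E,11R)-11-[(tert-butyldimethylsilyl)oxy]-2-({[tert-butyl(dimethyl)silyl]oxy}methyl)-6,10,14-trimethylpentadeca-1,9,13-triene-5,6-diol | C=C(CO[Si](C)(C)C(C)(C)C)CC[C@H](O)[C@](C)(O)CC/C=C(\C)[C@H](O[Si](C)(C)C(C)(C)C)CC=C(C)C | intermediate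
17 | acryloyl chloride (prop-2-enoyl chloride) | C=CC(Cl)=O | starting material
18 | (5S,6R,9E,11R)-11-[(tert-butyldimethylsilyl)oxy]-2-({[tert-butyl(dimethyl)silyl]oxy}methyl)-6-hydroxy-6,10,14-trimethylpentadeca-1,9,13-trien-5-yl prop-2-enoate | C=CC(=O)O[C@@H](CCC(=C)CO[Si](C)(C)C(C)(C)C)[C@](C)(O)CC/C=C(\C)[C@H](O[Si](C)(C)C(C)(C)C)CC=C(C)C | intermediate
19 | (7S)-4-({[tert-butyl(dimethyl)silyl]oxy}methyl)-7-{(2R,5E,7R)-7-[(tert-butyldimethylsilyl)oxy]-2-hydroxy-6,10-dimethylundeca-5,9-dien-2-yl}-6,7-dihydrooxepin-2(5H)-one | O=C1C=C(CO[Si](C)(C)C(C)(C)C)CC[C@@H]([C@](C)(O)CC/C=C(\C)[C@H](O[Si](C)(C)C(C)(C)C)CC=C(C)C)O1 | intermediate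
20 | (2E,6S,7R,10E,12R)-12-[(tert-butyldimethylsilyl)oxy]-3-({[tert-butyl(dimethyl)silyl]oxy}methyl)-7,11,15-trimethylhexadeca-2,10,14-triene-1,6,7-triol | OC/C=C(/CO[Si](C)(C)C(C)(C)C)CC[C@H](O)[C@](C)(O)CC/C=C(\C)[C@H](O[Si](C)(C)C(C)(C)C)CC=C(C)C | intermediate
21 | (2E,6S,7R,10E,12R)-12-[(tert-butyldimethylsilyl)oxy]-3-({[tert-butyl(dimethyl)silyl]oxy}methyl)-6,7-dihydroxy-7,11,15-trimethylhexadeca-2,10,14-trien-1-yl acetate | CC(=O)OC/C=C(/CO[Si](C)(C)C(C)(C)C)CC[C@H](O)[C@](C)(O)CC/C=C(\C)[C@H](O[Si](C)(C)C(C)(C)C)CC=C(C)C | intermediate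
22 | (2E,6S,7R,10E,12R)-12-[(tert-butyldimethylsilyl)oxy]-3-({[tert-butyl(dimethyl)silyl]oxy}methyl)-7-hydroxy-7,11,15-trimethyl-6-[(methylsulfonyl)oxy]hexadeca-2,10,14-trien-1-yl acetate | CC(=O)OC/C=C(/CO[Si](C)(C)C(C)(C)C)CC[C@H](OS(C)(=O)=O)[C@](C)(O)CC/C=C(\C)[C@H](O[Si](C)(C)C(C)(C)C)CC=C(C)C | intermediate
23 | (2E)-5-[(2R,3R)-3-{(3E,5R)-5-[(tert-butyldimethylsilyl)oxy]-4,8-dimethylnona-3,7-dien-1-yl}-3-methyloxiran-2-yl]-3-({[tert-butyl(dimethyl)silyl]oxy}methyl)pent-2-en-1-yl acetate | CC(=O)OC/C=C(/CO[Si](C)(C)C(C)(C)C)CC[C@H]1O[C@]1(C)CC/C=C(\C)[C@H](O[Si](C)(C)C(C)(C)C)CC=C(C)C | intermediate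
24 | CNP0323680.1, (2E)-5-[(2R,3R)-3-{(3E,5R)-5-hydroxy-4,8-dimethylnona-3,7-dien-1-yl}-3-methyloxiran-2-yl]-3-(hydroxymethyl)pent-2-en-1-yl acetate | CC(=O)OC/C=C(/CO)CC[C@H]1O[C@]1(C)CC/C=C(\C)[C@H](O)CC=C(C)C | target

Total step count: 18.
Longest linear sequence: 16 (steps 1–9 and 12–18); steps 10 and 11 make the allyl fragment.

Steps most likely to fail

Step 14. The closure joins an acrylate to a hindered 1,1-disubstituted alkene and may be slow, which would let ethenolysis or cross-metathesis of the C14=C15 isopropylidene group and oligomerisation compete. The fallback sets out from epoxide 11 and rejoins the route at triol 20, bypassing steps 12 to 15; it fixes the alkene geometry by trans-hydroalumination of an alkyne and forms the C3–C4 bond by B-alkyl Suzuki–Miyaura coupling. Dimethylsulfonium methylide (trimethylsulfonium iodide, n-BuLi, THF) would homologate the terminal epoxide of 11 to the allylic alcohol (3S,4R,7E,9R)-9-[(tert-butyldimethylsilyl)oxy]-4,8,12-trimethyltrideca-1,7,11-triene-3,4-diol F1. Separately, but-2-yne-1,4-diol would be monosilylated (NaH, TBSCl) to 4-[(tert-butyldimethylsilyl)oxy]but-2-yn-1-ol F2. Hydroxyl-directed trans-hydroalumination of this alkyne with NaAlH2(OCH2CH2OMe)2 and quenching with I2 should give (2Z)-4-[(tert-butyldimethylsilyl)oxy]-3-iodobut-2-en-1-ol F3, with iodine cis to C1. Hydroboration of the vinyl group of the allylic alcohol with excess 9-borabicyclo[3.3.1]nonane (the hydroxyls are borylated transiently and freed again in the aqueous base) would give 9-[(3S,4R,7E,9R)-9-[(tert-butyldimethylsilyl)oxy]-3,4-dihydroxy-4,8,12-trimethyltrideca-7,11-dien-1-yl]-9-borabicyclo[3.3.1]nonane F4. Coupling of this borane with the iodide in the same flask [PdCl2(dppf), AsPh3, Cs2CO3, DMF/THF/H2O] proceeds with retention of alkene geometry and would give 20.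

Step 12. Wurtz homocoupling during formation of the functionalised allylic Grignard reagent, or Payne-type rearrangement of the magnesium alkoxide of 11 before it is opened, would erode the coupling. The fallback sets out from epoxide 11 and rejoins at diol 16. The epoxide would be opened with the dianion of 2-methylprop-2-en-1-ol (n-BuLi, TMEDA, Et2O, 0 °C to rt) to give (5S,6R,9E,11R)-11-[(tert-butyldimethylsilyl)oxy]-2-(hydroxymethyl)-6,10,14-trimethylpentadeca-1,9,13-triene-5,6-diol F5. Selective silylation of its primary allylic hydroxyl (TBSCl, imidazole, CH2Cl2, −20 °C) would then give 16.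

Step 8. Partial carbocation character at C7 could leak stereospecificity, and the aqueous acid could strip the C12 silyl ether. The fallback sets out from epoxy alcohol 8 and rejoins at triol 9. Opening with benzoic acid mediated by Ti(OiPr)4 (CH2Cl2, rt), in which the titanium-bound alkoxide directs the carboxylate to C7 with inversion, would give (2S,3R,6E,8R)-8-[(tert-butyldimethylsilyl)oxy]-1,2-dihydroxy-3,7,11-trimethyldodeca-6,10-dien-3-yl benzoate F6. Any acyl-migrated isomers converge in the following methanolysis (K2CO3, MeOH), which would give 9.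

Further compounds
F1 | step 14 | (3S,4R,7E,9R)-9-[(tert-butyldimethylsilyl)oxy]-4,8,12-trimethyltrideca-1,7,11-triene-3,4-diol | C=C[C@H](O)[C@](C)(O)CC/C=C(\C)[C@H](O[Si](C)(C)C(C)(C)C)CC=C(C)C
F2 | step 14 | 4-[(tert-butyldimethylsilyl)oxy]but-2-yn-1-ol | OCC#CCO[Si](C)(C)C(C)(C)C
F3 | step 14 | (2Z)-4-[(tert-butyldimethylsilyl)oxy]-3-iodobut-2-en-1-ol | OC/C=C(\I)CO[Si](C)(C)C(C)(C)C
F4 | step 14 | 9-[(3S,4R,7E,9R)-9-[(tert-butyldimethylsilyl)oxy]-3,4-dihydroxy-4,8,12-trimethyltrideca-7,11-dien-1-yl]-9-borabicyclo[3.3.1]nonane | B1(CC[C@H](O)[C@](C)(O)CC/C=C(\C)[C@H](O[Si](C)(C)C(C)(C)C)CC=C(C)C)C2CCCC1CCC2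
F5 | step 12 | (5S,6R,9E,11R)-11-[(tert-butyldimethylsilyl)oxy]-2-(hydroxymethyl)-6,10,14-trimethylpentadeca-1,9,13-triene-5,6-diol | C=C(CO)CC[C@H](O)[C@](C)(O)CC/C=C(\C)[C@H](O[Si](C)(C)C(C)(C)C)CC=C(C)C
F6 | step 8 | (2S,3R,6E,8R)-8-[(tert-butyldimethylsilyl)oxy]-1,2-dihydroxy-3,7,11-trimethyldodeca-6,10-dien-3-yl benzoate | OC[C@H](O)[C@](C)(OC(=O)c1ccccc1)CC/C=C(\C)[C@H](O[Si](C)(C)C(C)(C)C)CC=C(C)C
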